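Ring A is disconnected across C1–C2 and C5–C10 as an intramolecular Diels–Alder adduct. The feature used is that C20, the oxygenated carbon on the quaternary benzylic C10, sits 1,4 across ring B from C7, the terminus of the C6=C7 styrene. A temporary C7–O–C20 ether ring (a 4-methylidene isochroman) therefore ties the 1,1-disubstituted alkene C1=C10 to a stereogenic C7 that carries the diene C5=C4(CO2Me)–C3=C2. One thermal cycloaddition closes rings A and B and sets C10 and C5 from C7. Later, methylation sets C4, and acid opens the ether into the C6=C7 alkene and the 19,20-lactone.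

Key step: step 11

Remark: abietane numbering is used for the target and all tricyclic intermediates (ring A C1–C5/C10, ring B C5–C10, ring C C8/C9/C11–C14, lactone C19(=O)–O–C20); compounds 1, 2, 9, 12, 15 and 20 are taken as commercial.

Step 1
Reactants: 1 1,2,4-trimethoxybenzene; 2 acetone
Product: 4 2-(2,3,6-trimethoxyphenyl)propan-2-ol, via aryllithium 3 (not isolated)
Conditions: n-BuLi, THF, 0 °C to rt; acetone, −78 °C to rt; H2O
Reagents that add atoms: none
Why: Directed ortho-lithiation should occur at the ring position flanked by two methoxy groups, and the aryllithium then adds to the ketone (1,2-addition of an organolithium).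

Step 2
Reactants: 4 2-(2,3,6-trimethoxyphenyl)propan-2-ol
Product: 5 1,2,4-trimethoxy-3-(propan-2-yl)benzene
Conditions: Et3SiH, CF3CO2H, CH2Cl2, 0 °C to rt
Reagents that add atoms: none
Why: Ionic hydrogenation, in which the tertiary benzylic cation stabilised by two ortho alkoxy groups is reduced by hydride transfer from the silane.

Step 3
Reactants: 5 1,2,4-trimethoxy-3-(propan-2-yl)benzene
Product: 6 2,4,5-trimethoxy-3-(propan-2-yl)benzaldehyde
Conditions: Cl2CHOCH3, TiCl4, CH2Cl2, −78 to 0 °C; H2O
Reagents that add atoms: dichloromethyl methyl ether, COC(Cl)Cl; water, O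
Why: Rieche formylation (electrophilic aromatic substitution) should go to the free position that is ortho and para to methoxy groups (the future C8) and not to the one para to the isopropyl group.

Step 4
Reactants: 6 2,4,5-trimethoxy-3-(propan-2-yl)benzaldehyde
Product: 8 2-iodo-3,4,6-trimethoxy-5-(propan-2-yl)benzaldehyde, via dilithio aminoalkoxide 7 (not isolated)
Conditions: LiN(CH3)CH2CH2N(CH3)2 (from the amine and n-BuLi), THF, −20 °C; n-BuLi, −20 °C; I2, −78 °C to rt; H2O
Reagents that add atoms: iodine, II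
Why: Directed ortho-metalation of the aldehyde masked in situ as an α-amino alkoxide, which together with the neighbouring methoxy group directs lithiation to the only free ring position (the future C9), followed by iodination of the aryllithium.

Step 5
Reactants: 8 2-iodo-3,4,6-trimethoxy-5-(propan-2-yl)benzaldehyde; 9 trimethyl(prop-2-en-1-yloxy)silane
Product: 10 1-[bis(prop-2-en-1-yloxy)methyl]-2-iodo-3,4,6-trimethoxy-5-(propan-2-yl)benzene
Conditions: 9 (2.5 equiv), Me3SiOTf (cat.), CH2Cl2, −78 to −20 °C; pyridine quench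
Reagents that add atoms: none
Why: Acetalisation of the hindered aldehyde with an alkoxysilane under silyl triflate catalysis is driven by formation of hexamethyldisiloxane.

Step 6
Reactants: 10 1-[bis(prop-2-en-1-yloxy)methyl]-2-iodo-3,4,6-trimethoxy-5-(propan-2-yl)benzene
Product: 11 5,6,8-trimethoxy-4-methylidene-7-(propan-2-yl)-1-(prop-2-en-1-yloxy)-3,4-dihydro-1H-2-benzopyran (racemic)
Conditions: Pd(OAc)2 (5 mol %), PPh3, Ag2CO3, CH3CN, 60 °C
Reagents that add atoms: none
Why: Intramolecular Heck reaction, in which 6-exo-trig carbopalladation of one allyl ether and β-hydride elimination of the only β-hydrogen (on C10) give the exocyclic alkene C1=C10, the silver salt holding back re-addition of the palladium hydride.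

Step 7
Reactants: 11 5,6,8-trimethoxy-4-methylidene-7-(propan-2-yl)-1-(prop-2-en-1-yloxy)-3,4-dihydro-1H-2-benzopyran; 12 tert-butyl[(1-methoxyethenyl)oxy]dimethylsilane
Product: 14 methyl 2-[(1S)-5,6,8-trimethoxy-4-methylidene-7-(propan-2-yl)-3,4-dihydro-1H-2-benzopyran-1-yl]acetate, via chloroisochroman 13 (not isolated)
Conditions: BCl3, CH2Cl2, −78 to 0 °C, then evaporation; 12, chiral amide–thiourea catalyst (tert-leucine amide of a 2-arylpyrrolidine, N′-3,5-bis(trifluoromethyl)phenyl thiourea, 10 mol %), t-BuOCH3, −78 °C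
Reagents that add atoms: none
Why: Enantioselective Mukaiyama-type addition of a silyl ketene acetal to the oxocarbenium ion under chloride-binding thiourea catalysis, with the catalyst enantiomer chosen so that the new centre (C7 of the skeleton) is (S).

Step 8
Reactants: 15 methyl 2-[bis(2,2,2-trifluoroethoxy)phosphoryl]acetate
Product: 17 methyl 2-bromo-2-[bis(2,2,2-trifluoroethoxy)phosphoryl]acetate (racemic), via sodium phosphonate 16 (not isolated)
Conditions: NaH (1.0 equiv), THF, 0 °C; N-bromosuccinimide (1.0 equiv), −78 to 0 °C; dilute aqueous HCl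
Reagents that add atoms: N-bromosuccinimide, O=C1CCC(=O)N1Br
Why: Electrophilic α-bromination of the stabilised phosphonate carbanion gives the bromo Horner–Wadsworth–Emmons reagent.

Step 9
Reactants: 14 methyl 2-[(1S)-5,6,8-trimethoxy-4-methylidene-7-(propan-2-yl)-3,4-dihydro-1H-2-benzopyran-1-yl]acetate; 17 methyl 2-bromo-2-[bis(2,2,2-trifluoroethoxy)phosphoryl]acetate
Product: 19 methyl (2E)-2-bromo-4-[(1S)-5,6,8-trimethoxy-4-methylidene-7-(propan-2-yl)-3,4-dihydro-1H-2-benzopyran-1-yl]but-2-enoate, via aldehyde 18 (not isolated)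
Conditions: i-Bu2AlH (1.1 equiv), CH2Cl2, −78 °C; then 17, KN(SiMe3)2, 18-crown-6, THF, −78 to −40 °C; KNaC4H4O6 (aq)
Reagents that add atoms: none
Why: Partial reduction of the ester and in situ Horner–Wadsworth–Emmons olefination with the trifluoroethyl phosphonate (Still–Gennari-type kinetic control) should give the (E)-α-bromoacrylate, in which the ester is cis to the C6 chain.

Step 10
Reactants: 19 methyl (2E)-2-bromo-4-[(1S)-5,6,8-trimethoxy-4-methylidene-7-(propan-2-yl)-3,4-dihydro-1H-2-benzopyran-1-yl]but-2-enoate; 20 2-ethenyl-4,4,5,5-tetramethyl-1,3,2-dioxaborolane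
Product: 21 methyl (2Z)-2-ethenyl-4-[(1S)-5,6,8-trimethoxy-4-methylidene-7-(propan-2-yl)-3,4-dihydro-1H-2-benzopyran-1-yl]but-2-enoate
Conditions: Pd(dppf)Cl2 (5 mol %), Cs2CO3, THF/H2O (10:1), 45 °C
Reagents that add atoms: none
Why: Suzuki–Miyaura coupling proceeds with retention at the bromoalkene, so the vinyl group ends up trans to the chain and the diene C5=C4–C3=C2 carries its tether on the outside (E-diene).

Step 11
Reactants: 21 methyl (2Z)-2-ethenyl-4-[(1S)-5,6,8-trimethoxy-4-methylidene-7-(propan-2-yl)-3,4-dihydro-1H-2-benzopyran-1-yl]but-2-enoate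
Product: 22 methyl (5R,7S,10R)-7,20-epoxy-11,12,14-trimethoxy-18-norabieta-3,8,11,13-tetraen-19-oate (7β,20-ether bridge, 5α-H, C3=C4 enoate)
Conditions: PhCH3 (0.01 M), BHT (10 mol %), base-washed sealed tube, 180 °C
Reagents that add atoms: none
Why: A thermal, concerted but asynchronous [4+2] cycloaddition joins the diene C5=C4(CO2Me)–C3=C2 to the exocyclic alkene C1=C10; the closest known type is the type 1 intramolecular Diels–Alder reaction of a 1,7,9-decatriene with an unactivated 1,1-disubstituted styrene-type dienophile. Ring A is closed by the cycloaddition itself (six-membered, boat-like transition state), and ring B is closed in the fused mode by the C5–C10 bond, transannularly across the boat form of the dihydropyran, which gives the 2-oxabicyclo[2.2.2]octene core known from 7,20-bridged abietanes. C10 is controlled by C7: the arm C7–C6–C5 can reach only the alkene face syn to it, and the peri C14 methoxy group already holds this arm pseudoaxial. C5 is controlled by the orientation of the diene: its C3–C4(CO2Me) edge should lie over the slim CH2–O bridge and not over the methoxylated arene, which puts H5 anti to C20 (trans A/B relationship). The step needs the E-diene, secured by the (2Z)-enoate from steps 9 and 10, and the fused regiochemistry, secured by the short tether in spite of the mismatched polarity. High dilution and a radical inhibitor are used to hold back dimerisation of the 2-carbomethoxydiene.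

Step 12
Reactants: 22 methyl (5R,7S,10R)-7,20-epoxy-11,12,14-trimethoxy-18-norabieta-3,8,11,13-tetraen-19-oate
Product: 24 methyl (4S,5R,7S,10R)-7,20-epoxy-11,12,14-trimethoxyabieta-2,8,11,13-tetraen-19-oate (4α-methyl, 4β-ester), via lithium dienolate 23 (not isolated)
Conditions: LiN(i-Pr)2 (1.3 equiv), DMPU, THF, −78 °C; CH3I, −78 to 0 °C
Reagents that add atoms: iodomethane, CI
Why: Deconjugative α-alkylation of the extended enolate, in which iodomethane should attack C4 from the α face because the axial C20 bridge carbon shields the β face in a 1,3-diaxial sense, so that the ester ends up β and cis to C20.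

Step 13
Reactants: 24 methyl (4S,5R,7S,10R)-7,20-epoxy-11,12,14-trimethoxyabieta-2,8,11,13-tetraen-19-oate
Product: 25 methyl (4S,5R,7S,10R)-7,20-epoxy-11,12,14-trimethoxyabieta-8,11,13-trien-19-oate
Conditions: H2 (1 atm), [Ir(cod)(PCy3)(py)]PF6 (5 mol %), CH2Cl2, rt
Reagents that add atoms: none
Why: Homogeneous catalytic hydrogenation should saturate the cis-disubstituted C2=C3 alkene without hydrogenolysis of the benzylic C7–O bond.

Step 14
Reactants: 25 methyl (4S,5R,7S,10R)-7,20-epoxy-11,12,14-trimethoxyabieta-8,11,13-trien-19-oate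
Product: 27 (4S,5R,10R)-11,12,14-trimethoxyabieta-6,8,11,13-tetraen-19,20-olide, via hydroxy ester 26 (not isolated)
Conditions: TsOH·H2O (0.2 equiv), PhCH3, 80 °C
Reagents that add atoms: none
Why: Acid-induced E1 opening of the benzylic ether (the C7 cation is stabilised by the ortho and para methoxy groups and loses H6) gives the C6=C7 styrene and frees the C20 hydroxyl, which lactonises onto the 1,3-diaxial C19 methyl ester (acid-catalysed transesterification) and so pulls the sequence forward.

Step 15
Reactants: 27 (4S,5R,10R)-11,12,14-trimethoxyabieta-6,8,11,13-tetraen-19,20-olide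
Product: 28 (4S,5R,10R)-12-methoxy-11,14-dioxoabieta-6,8,12-trien-19,20-olide
Conditions: (NH4)2Ce(NO3)6 (2.5 equiv), CH3CN/H2O (2:1), 0 °C
Reagents that add atoms: water, O
Why: Oxidative demethylation of the para-dimethoxyarene (C11/C14) by a one-electron oxidant should give the para-quinone and leave the C12 methoxy group as a vinylogous ester.

Step 16
Reactants: 28 (4S,5R,10R)-12-methoxy-11,14-dioxoabieta-6,8,12-trien-19,20-olide
Product: 29 (4S,5R,10R)-12-hydroxy-11,14-dioxoabieta-6,8,12-trien-19,20-olide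
Conditions: BCl3 (1.5 equiv), CH2Cl2, −78 to 0 °C; H2O
Reagents that add atoms: none
Why: Chelation-assisted Lewis acid O-demethylation, in which boron bound to the C11 carbonyl oxygen activates the neighbouring methyl ether of the methoxyquinone for attack by chloride.

Step 17
Reactants: 29 (4S,5R,10R)-12-hydroxy-11,14-dioxoabieta-6,8,12-trien-19,20-olide
Product: 30 (4S,5R,10R)-12-acetoxy-11,14-dioxoabieta-6,8,12-trien-19,20-olide (target, CNP0596241.1)
Conditions: Ac2O, pyridine, DMAP (cat.), CH2Cl2, 0 °C
Reagents that add atoms: acetic anhydride, CC(=O)OC(C)=O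
Why: O-Acylation (esterification) of the acidic hydroxyquinone gives the 12-acetate.

Compound list
1 | 1,2,4-trimethoxybenzene | COc1ccc(OC)c(OC)c1 | starting material
2 | acetone | CC(C)=O | starting material
3 | 2,3,6-trimethoxyphenyllithium | [Li]c1c(OC)c(OC)ccc1OC | intermediate
4 | 2-(2,3,6-trimethoxyphenyl)propan-2-ol | COc1ccc(OC)c(C(C)(C)O)c1OC | intermediate
5 | 1,2,4-trimethoxy-3-(propan-2-yl)benzene | COc1ccc(OC)c(C(C)C)c1OC | intermediate
6 | 2,4,5-trimethoxy-3-(propan-2-yl)benzaldehyde | COc1c(C(C)C)c(OC)c(C=O)cc1OC | intermediate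
7 | ortho-lithiated lithium α-amino alkoxide of 6 | COc1c(C(C)C)c(OC)c(C(O[Li])N(C)CCN(C)C)c([Li])c1OC | intermediate
8 | 2-iodo-3,4,6-trimethoxy-5-(propan-2-yl)benzaldehyde | COc1c(C(C)C)c(OC)c(C=O)c(I)c1OC | intermediate
9 | trimethyl(prop-2-en-1-yloxy)silane | C=CCO[Si](C)(C)C | starting material
10 | 1-[bis(prop-2-en-1-yloxy)methyl]-2-iodo-3,4,6-trimethoxy-5-(propan-2-yl)benzene | COc1c(C(C)C)c(OC)c(C(OCC=C)OCC=C)c(I)c1OC | intermediate
11 | 5,6,8-trimethoxy-4-methylidene-7-(propan-2-yl)-1-(prop-2-en-1-yloxy)-3,4-dihydro-1H-2-benzopyran (racemic) | COc1c(C(C)C)c(OC)c2c(c1OC)C(=C)COC2OCC=C | intermediate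
12 | tert-butyl[(1-methoxyethenyl)oxy]dimethylsilane | C=C(OC)O[Si](C)(C)C(C)(C)C | starting material
13 | 1-chloro-5,6,8-trimethoxy-4-methylidene-7-(propan-2-yl)-3,4-dihydro-1H-2-benzopyran | COc1c(C(C)C)c(OC)c2c(c1OC)C(=C)COC2Cl | intermediate
14 | methyl 2-[(1S)-5,6,8-trimethoxy-4-methylidene-7-(propan-2-yl)-3,4-dihydro-1H-2-benzopyran-1-yl]acetate | COc1c(C(C)C)c(OC)c2c(c1OC)C(=C)CO[C@H]2CC(=O)OC | intermediate
15 | methyl 2-[bis(2,2,2-trifluoroethoxy)phosphoryl]acetate | COC(=O)CP(=O)(OCC(F)(F)F)OCC(F)(F)F | starting material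
16 | sodium salt of 15 (phosphonate carbanion) | [Na+].COC(=O)[CH-]P(=O)(OCC(F)(F)F)OCC(F)(F)F | intermediate
17 | methyl 2-bromo-2-[bis(2,2,2-trifluoroethoxy)phosphoryl]acetate (racemic) | COC(=O)C(Br)P(=O)(OCC(F)(F)F)OCC(F)(F)F | intermediate
18 | 2-[(1S)-5,6,8-trimethoxy-4-methylidene-7-(propan-2-yl)-3,4-dihydro-1H-2-benzopyran-1-yl]acetaldehyde | COc1c(C(C)C)c(OC)c2c(c1OC)C(=C)CO[C@H]2CC=O | intermediate
19 | methyl (2E)-2-bromo-4-[(1S)-5,6,8-trimethoxy-4-methylidene-7-(propan-2-yl)-3,4-dihydro-1H-2-benzopyran-1-yl]but-2-enoate | COc1c(C(C)C)c(OC)c2c(c1OC)C(=C)CO[C@H]2C/C=C(/Br)C(=O)OC | intermediate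
20 | 2-ethenyl-4,4,5,5-tetramethyl-1,3,2-dioxaborolane | C=CB1OC(C)(C)C(C)(C)O1 | starting material
21 | methyl (2Z)-2-ethenyl-4-[(1S)-5,6,8-trimethoxy-4-methylidene-7-(propan-2-yl)-3,4-dihydro-1H-2-benzopyran-1-yl]but-2-enoate | COc1c(C(C)C)c(OC)c2c(c1OC)C(=C)CO[C@H]2C/C=C(/C=C)C(=O)OC | intermediate
22 | methyl (5R,7S,10R)-7,20-epoxy-11,12,14-trimethoxy-18-norabieta-3,8,11,13-tetraen-19-oate | COc1c(C(C)C)c(OC)c2c(c1OC)[C@]13CCC=C(C(=O)OC)[C@@H]3C[C@@H]2OC1 | intermediate
23 | lithium dienolate of 22 (C2=C3–C4=C19) | COc1c(C(C)C)c(OC)c2c(c1OC)[C@]13CC=CC(=C(O[Li])OC)[C@@H]3C[C@@H]2OC1 | intermediate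
24 | methyl (4S,5R,7S,10R)-7,20-epoxy-11,12,14-trimethoxyabieta-2,8,11,13-tetraen-19-oate | COc1c(C(C)C)c(OC)c2c(c1OC)[C@]13CC=C[C@](C)(C(=O)OC)[C@@H]3C[C@@H]2OC1 | intermediate
25 | methyl (4S,5R,7S,10R)-7,20-epoxy-11,12,14-trimethoxyabieta-8,11,13-trien-19-oate | COc1c(C(C)C)c(OC)c2c(c1OC)[C@]13CCC[C@](C)(C(=O)OC)[C@@H]3C[C@@H]2OC1 | intermediate
26 | methyl (4S,5R,10R)-20-hydroxy-11,12,14-trimethoxyabieta-6,8,11,13-tetraen-19-oate | COc1c(C(C)C)c(OC)c2c(c1OC)[C@@]1(CO)CCC[C@](C)(C(=O)OC)[C@@H]1C=C2 | intermediate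
27 | (4S,5R,10R)-11,12,14-trimethoxyabieta-6,8,11,13-tetraen-19,20-olide | COc1c(C(C)C)c(OC)c2c(c1OC)[C@]13CCC[C@](C)(C(=O)OC1)[C@@H]3C=C2 | intermediate
28 | (4S,5R,10R)-12-methoxy-11,14-dioxoabieta-6,8,12-trien-19,20-olide | COC1=C(C(C)C)C(=O)C2=C(C1=O)[C@]13CCC[C@](C)(C(=O)OC1)[C@@H]3C=C2 | intermediate
29 | (4S,5R,10R)-12-hydroxy-11,14-dioxoabieta-6,8,12-trien-19,20-olide | OC1=C(C(C)C)C(=O)C2=C(C1=O)[C@]13CCC[C@](C)(C(=O)OC1)[C@@H]3C=C2 | intermediate
30 | (4S,5R,10R)-12-acetoxy-11,14-dioxoabieta-6,8,12-trien-19,20-olide | CC(=O)OC1=C(C(C)C)C(=O)C2=C(C1=O)[C@]13CCC[C@](C)(C(=O)OC1)[C@@H]3C=C2 | target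

Total step count: 17. Longest linear sequence: 16 steps (steps 1–7 and 9–17; step 8 makes the olefination reagent).

Steps most likely to fail

Step 11 (key step). The cycloaddition may be too slow at temperatures the substrate tolerates, so that dimerisation of the diene ester or migration of the exocyclic double bond into the ring competes, and the two diene orientations that decide C5 may be poorly discriminated. The fallback sets out from 21 and comes back at 22. It is a radical-cation Diels–Alder reaction under visible-light photoredox catalysis (Ru(bpz)3(PF6)2, air, CH3NO2, rt): one-electron oxidation of the electron-rich aryl alkene should let the same two bonds form stepwise at room temperature in one operation, with the tether still fixing the face at C10. It makes no new compound (F0).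

Step 7. An uncatalysed background addition to the strongly stabilised, peri-methoxylated oxocarbenium ion may erode the enantioselectivity, and BCl3 may cleave aryl methyl ethers. The fallback sets out from 8 and comes back at 14, setting the carbinol centre on the aldehyde instead. A catalytic asymmetric Mukaiyama acetate aldol addition of 12 (Ti(O-i-Pr)4 with a chiral BINOL-derived Schiff-base ligand) should give methyl (3S)-3-[(tert-butyldimethylsilyl)oxy]-3-[2-iodo-3,4,6-trimethoxy-5-(propan-2-yl)phenyl]propanoate F1. Bu4NF then gives methyl (3S)-3-hydroxy-3-[2-iodo-3,4,6-trimethoxy-5-(propan-2-yl)phenyl]propanoate F2, and allyl bromide with Ag2O gives methyl (3S)-3-[2-iodo-3,4,6-trimethoxy-5-(propan-2-yl)phenyl]-3-(prop-2-en-1-yloxy)propanoate F3. The Heck cyclisation of step 6 (Pd(OAc)2, PPh3, Ag2CO3) then closes the dihydropyran and gives 14.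

Step 14. Re-closure of the ether, capture of the C7 cation by the ester, or cationic oligomerisation of the electron-rich styrene may outrun lactonisation. The fallback sets out from 25 and comes back at 27. Ionic hydrogenation of the benzylic ether (Et3SiH, CF3CO2H, CH2Cl2) traps the C7 cation with hydride, and the freed C20 alcohol lactonises (TsOH·H2O, PhCH3, 80 °C) to (4S,5R,10R)-11,12,14-trimethoxyabieta-8,11,13-trien-19,20-olide F4. Benzylic dehydrogenation with DDQ (dioxane, 80 °C) then introduces C6=C7 and gives 27.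

Further compounds
F0 | step 11 | none | none
F1 | step 7 | methyl (3S)-3-[(tert-butyldimethylsilyl)oxy]-3-[2-iodo-3,4,6-trimethoxy-5-(propan-2-yl)phenyl]propanoate | COc1c(C(C)C)c(OC)c([C@@H](O[Si](C)(C)C(C)(C)C)CC(=O)OC)c(I)c1OC
F2 | step 7 | methyl (3S)-3-hydroxy-3-[2-iodo-3,4,6-trimethoxy-5-(propan-2-yl)phenyl]propanoate | COc1c(C(C)C)c(OC)c([C@@H](O)CC(=O)OC)c(I)c1OC
F3 | step 7 | methyl (3S)-3-[2-iodo-3,4,6-trimethoxy-5-(propan-2-yl)phenyl]-3-(prop-2-en-1-yloxy)propanoate | COc1c(C(C)C)c(OC)c([C@@H](OCC=C)CC(=O)OC)c(I)c1OC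
F4 | step 14 | (4S,5R,10R)-11,12,14-trimethoxyabieta-8,11,13-trien-19,20-olide | COc1c(C(C)C)c(OC)c2c(c1OC)[C@]13CCC[C@](C)(C(=O)OC1)[C@@H]3CC2
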